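## Retrosynthetic overview

1. The target is opened at the C2–O bond: the dihydrofuran ring is the only ring built and is closed last, from a permethylated 1,2,2-triarylethanol, by BBr3 (ring closure plus global demethylation, C2 settling trans to C3).
2. The triarylethanol comes from the ring B Grignard reagent and an (S)-2,2-diarylacetaldehyde (C2–ring B bond).
3. The (S)-aldehyde comes from an (E)-stilbene by an enantioselective oxidative 1,2-aryl shift with a chiral aryl-λ3-iodane. Ring A moves from the future C2 to the future C3, which makes the congested ring A–C3 bond and sets C3.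
4. The stilbene comes from a Mizoroki–Heck coupling of the ring A iodide with 3,5-dimethoxystyrene. The iodide comes from ortho-lithiation/iodination of the ring A–ring D bibenzyl, itself made from the same styrene and 4-iodoanisole by hydroboration/B-alkyl Suzuki–Miyaura coupling.
5. All four benzene rings are bought intact: rings A, B and C from resorcinol (via 1,3-dimethoxybenzene), ring D from 4-iodophenol, and both two-carbon bridges from vinyl bromide.

Labels: benzofuran numbering (C2, C3); ring A = benzo ring, ring B = 2,4-dihydroxyphenyl on C2, ring C = 3,5-dihydroxyphenyl on C3, ring D = 4-hydroxyphenyl of the side chain. The target is the trans-(2S,3S) isomer.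

The lactate-derived aryl-λ3-iodane is defined as the antipode that gives the (S)-aldehyde; both antipodes are accessible, one from each lactate enantiomer.

## Route

Step 1
Reactants: 1 resorcinol
Product: 2 1,3-dimethoxybenzene
Conditions: Me2SO4 (2.5 equiv), K2CO3 (3 equiv), acetone, reflux
Reagents that add atoms: dimethyl sulfate, COS(=O)(=O)OC
Why: Double Williamson O-methylation of the phenoxides is the standard preparation of resorcinol dimethyl ether and installs the methyl ethers that later direct C–H borylation and lithiation.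

Step 2
Reactants: 2 1,3-dimethoxybenzene; 3 vinyl bromide (bromoethene)
Product: 5 1-ethenyl-3,5-dimethoxybenzene (3,5-dimethoxystyrene), via pinacol boronate 4 (not isolated)
Conditions: B2pin2 (0.6 equiv), [Ir(cod)(OMe)]2 (1.5 mol%), dtbpy (3 mol%), THF, 80 °C; then vinyl bromide (1 M in THF, 1.5 equiv), Pd(dppf)Cl2 (3 mol%), 3 M aq KOH, 60 °C, sealed
Reagents that add atoms: bis(pinacolato)diboron, CC1(C)OB(OC1(C)C)B1OC(C)(C)C(C)(C)O1 (boryl group of 4 only)
Why: Sterically governed C–H borylation with [Ir(cod)(OMe)]2/dtbpy takes place only at C5, meta to both methoxy groups, and the boronate is vinylated in the same pot by Suzuki–Miyaura coupling with Pd(dppf)Cl2.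

Step 3
Reactants: 6 4-iodophenol
Product: 7 1-iodo-4-methoxybenzene (4-iodoanisole)
Conditions: MeI (1.5 equiv), K2CO3, acetone, reflux
Reagents that add atoms: iodomethane, CI
Why: Williamson O-methylation masks the ring D phenol, which would otherwise be oxidised by the trivalent-iodine reagent of step 7.

Step 4
Reactants: 5 3,5-dimethoxystyrene; 7 4-iodoanisole
Product: 9 1,3-dimethoxy-5-[2-(4-methoxyphenyl)ethyl]benzene, via alkyl-9-BBN borane 8 (not isolated)
Conditions: 9-BBN (0.5 M in THF, 1.1 equiv), 0 °C → rt; then 7, Pd(dppf)Cl2 (3 mol%), 3 M aq NaOH, THF, 65 °C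
Reagents that add atoms: 9-borabicyclo[3.3.1]nonane, B1C2CCCC1CCC2 (borane unit of 8 only)
Why: Anti-Markovnikov hydroboration followed by B-alkyl Suzuki–Miyaura coupling joins the primary alkylborane to the aryl iodide and gives the saturated two-carbon bridge directly.

Step 5
Reactants: 9 1,3-dimethoxy-5-[2-(4-methoxyphenyl)ethyl]benzene
Product: 11 2-iodo-1,3-dimethoxy-5-[2-(4-methoxyphenyl)ethyl]benzene, via aryllithium 10 (not isolated)
Conditions: n-BuLi (1.2 equiv), TMEDA, THF, 0 °C → rt; I2 (1.3 equiv), −78 °C → rt
Reagents that add atoms: n-butyllithium, [Li]CCCC (lithium of 10 only); iodine, II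
Why: Directed ortho-metalation removes the proton between the two methoxy groups of ring A, by far the most activated ring position, and iodine quench gives the iodide at the future C3a.

Step 6
Reactants: 11 2-iodo-1,3-dimethoxy-5-[2-(4-methoxyphenyl)ethyl]benzene; 5 3,5-dimethoxystyrene
Product: 12 2-[(E)-2-(3,5-dimethoxyphenyl)ethenyl]-1,3-dimethoxy-5-[2-(4-methoxyphenyl)ethyl]benzene
Conditions: Pd(OAc)2 (5 mol%), n-Bu4NCl (1 equiv), K2CO3 (2.5 equiv), DMF, 100 °C
Reagents that add atoms: none
Why: Mizoroki–Heck coupling under Jeffery conditions arylates the terminal alkene carbon and syn β-hydride elimination gives the (E)-stilbene, aryl iodides tolerating the two ortho methoxy groups.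

Step 7
Reactants: 12 (E)-stilbene
Product: 14 (2S)-2-(3,5-dimethoxyphenyl)-2-{2,6-dimethoxy-4-[2-(4-methoxyphenyl)ethyl]phenyl}acetaldehyde, via dimethyl acetal 13 (not isolated)
Conditions: the appropriate enantiomer of twofold-symmetric ArI(OAc)2 [Ar = 2,6-bis(1-methoxycarbonylethoxy)phenyl] (1.3 equiv), TsOH·H2O (1.5 equiv), MeOH (10 equiv), CH2Cl2/CF3CH2OH 10:1, −78 → −40 °C; then H2O/THF, 0 °C, 1 h; NaHCO3
Reagents that add atoms: methanol, CO (methoxy groups of 13 only); water, O (aldehyde oxygen of 14)
Why: Proposed new method: the twofold-symmetric lactate aryl-λ3-iodane adds to one face of the alkene with iodine on the 3,5-dimethoxybenzylic carbon and methanol anti on the carbon that ring A stabilises, and the very electron-rich ring A then shifts 1,2 through a phenonium ion with inversion, expelling ArI, so that the chosen face fixes the new diaryl stereocentre as S and the methoxycarbenium ion is trapped as acetal 13 and hydrolysed in the flask; the closest known reaction types are the racemic trivalent-iodine oxidative rearrangement of stilbenes to 2,2-diarylacetaldehyde acetals and the enantioselective lactate-iodane rearrangement of 1,1-disubstituted alkenes to α-aryl ketones, here extended to an unsymmetrical 1,2-diarylethene.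

Step 8
Reactants: 2 1,3-dimethoxybenzene
Product: 15 1-bromo-2,4-dimethoxybenzene
Conditions: NBS (1.0 equiv), MeCN, 0 °C → rt
Reagents that add atoms: N-bromosuccinimide, O=C1CCC(=O)N1Br
Why: Electrophilic aromatic bromination goes para to one and ortho to the other methoxy group, the position between them being hindered, which gives the 2,4-dioxygenated pattern of ring B.

Step 9
Reactants: 14 (S)-aldehyde; 15 1-bromo-2,4-dimethoxybenzene
Product: 17 (2S)-1-(2,4-dimethoxyphenyl)-2-(3,5-dimethoxyphenyl)-2-{2,6-dimethoxy-4-[2-(4-methoxyphenyl)ethyl]phenyl}ethan-1-ol (both C1 epimers), via aryl Grignard reagent 16 (not isolated)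
Conditions: 15 (2 equiv), Mg, THF, 40 °C; then LaCl3·2LiCl (0.3 equiv), 14, THF, −78 °C; NH4Cl aq
Reagents that add atoms: magnesium, [Mg] (in 16 only)
Why: Grignard addition to the aldehyde, with LaCl3·2LiCl activating the carbonyl and suppressing enolisation so that the diaryl stereocentre is kept, forms the C2–ring B bond; the new carbinol centre is uncontrolled and irrelevant because it is ionised in step 10.

Step 10
Reactants: 17 triarylethanol
Product: 19 (2S,3S)-2-(2,4-dihydroxyphenyl)-3-(3,5-dihydroxyphenyl)-6-[2-(4-hydroxyphenyl)ethyl]-2,3-dihydro-1-benzofuran-4-ol (target; trans), via hexamethyl ether 18 (not isolated)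
Conditions: BBr3 (1 M in CH2Cl2, 12 equiv), CH2Cl2, −78 °C → rt; MeOH then NaHCO3 aq, 0 °C
Reagents that add atoms: none
Why: BBr3 ionises the benzylic alcohol to a cation stabilised by the 2,4-dioxygenated ring B, either of the two equivalent ortho methoxy oxygens of ring A closes the five-membered ring and bromide removes its methyl group (SN1 cyclodehydration with neighbouring-group participation), the six remaining aryl methyl ethers are then cleaved, and C2 closes, and can equilibrate by reversible C2–O ionisation, trans to the C3 aryl group, so 3S gives 2S.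

## Compound list

1 | resorcinol (benzene-1,3-diol) | Oc1cccc(O)c1 | starting material
2 | 1,3-dimethoxybenzene | COc1cccc(OC)c1 | intermediate
3 | vinyl bromide (bromoethene) | C=CBr | starting material
4 | 2-(3,5-dimethoxyphenyl)-4,4,5,5-tetramethyl-1,3,2-dioxaborolane | COc1cc(OC)cc(c1)B1OC(C)(C)C(C)(C)O1 | intermediate
5 | 1-ethenyl-3,5-dimethoxybenzene | C=Cc1cc(OC)cc(OC)c1 | intermediate
6 | 4-iodophenol | Oc1ccc(I)cc1 | starting material
7 | 1-iodo-4-methoxybenzene | COc1ccc(I)cc1 | intermediate
8 | 9-[2-(3,5-dimethoxyphenyl)ethyl]-9-borabicyclo[3.3.1]nonane | COc1cc(CCB2C3CCCC2CCC3)cc(OC)c1 | intermediate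
9 | 1,3-dimethoxy-5-[2-(4-methoxyphenyl)ethyl]benzene | COc1ccc(CCc2cc(OC)cc(OC)c2)cc1 | intermediate
10 | {2,6-dimethoxy-4-[2-(4-methoxyphenyl)ethyl]phenyl}lithium | [Li]c1c(OC)cc(CCc2ccc(OC)cc2)cc1OC | intermediate
11 | 2-iodo-1,3-dimethoxy-5-[2-(4-methoxyphenyl)ethyl]benzene | COc1ccc(CCc2cc(OC)c(I)c(OC)c2)cc1 | intermediate
12 | 2-[(E)-2-(3,5-dimethoxyphenyl)ethenyl]-1,3-dimethoxy-5-[2-(4-methoxyphenyl)ethyl]benzene | COc1ccc(CCc2cc(OC)c(/C=C/c3cc(OC)cc(OC)c3)c(OC)c2)cc1 | intermediate
13 | 2-[(1S)-1-(3,5-dimethoxyphenyl)-2,2-dimethoxyethyl]-1,3-dimethoxy-5-[2-(4-methoxyphenyl)ethyl]benzene | COC(OC)[C@H](c1c(OC)cc(CCc2ccc(OC)cc2)cc1OC)c1cc(OC)cc(OC)c1 | intermediate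
14 | (2S)-2-(3,5-dimethoxyphenyl)-2-{2,6-dimethoxy-4-[2-(4-methoxyphenyl)ethyl]phenyl}acetaldehyde | O=C[C@H](c1c(OC)cc(CCc2ccc(OC)cc2)cc1OC)c1cc(OC)cc(OC)c1 | intermediate
15 | 1-bromo-2,4-dimethoxybenzene | COc1ccc(Br)c(OC)c1 | intermediate
16 | (2,4-dimethoxyphenyl)magnesium bromide | COc1ccc([Mg]Br)c(OC)c1 | intermediate
17 | (2S)-1-(2,4-dimethoxyphenyl)-2-(3,5-dimethoxyphenyl)-2-{2,6-dimethoxy-4-[2-(4-methoxyphenyl)ethyl]phenyl}ethan-1-ol, both C1 epimers | OC(c1ccc(OC)cc1OC)[C@H](c1c(OC)cc(CCc2ccc(OC)cc2)cc1OC)c1cc(OC)cc(OC)c1 | intermediate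
18 | (2S,3S)-2-(2,4-dimethoxyphenyl)-3-(3,5-dimethoxyphenyl)-4-methoxy-6-[2-(4-methoxyphenyl)ethyl]-2,3-dihydro-1-benzofuran (trans) | COc1ccc(CCc2cc(OC)c3c(c2)O[C@H](c2ccc(OC)cc2OC)[C@H]3c2cc(OC)cc(OC)c2)cc1 | intermediate
19 | (2S,3S)-2-(2,4-dihydroxyphenyl)-3-(3,5-dihydroxyphenyl)-6-[2-(4-hydroxyphenyl)ethyl]-2,3-dihydro-1-benzofuran-4-ol (trans) | Oc1ccc(CCc2cc(O)c3c(c2)O[C@H](c2ccc(O)cc2O)[C@H]3c2cc(O)cc(O)c2)cc1 | target

## Step count and risks

Total: 10 steps. Longest linear sequence: 8 steps (1, 2, 4, 5, 6, 7, 9, 10); steps 3 and 8 are one-step branches.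

Steps most likely to fail:

Step 7 (the proposed method). The trivalent-iodine reagent may oxidise the electron-rich rings instead of the alkene, vicinal dimethoxylation may compete with the aryl shift, and the enantioselectivity on a 1,2-diarylethene is untested. The fallback uses known chemistry and sets out from 12. Treatment with PhI(OH)OTs in MeOH at room temperature, the established racemic oxidative rearrangement of stilbenes, gives the racemic dimethyl acetal F1. Preparative chiral-phase SFC separates the (S)-acetal 13 from the (R)-acetal F2, which is set aside. Isolated 13 is hydrolysed with catalytic TsOH in wet acetone at 0 °C, and the route is rejoined at 14.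

Step 9. The α,α-diaryl aldehyde 14 can be enolised by the basic Grignard reagent, which lowers the yield and can erode the ee. The fallback avoids the free aldehyde and sets out from 13, isolated by leaving out the water/THF stage of step 7. Friedel–Crafts arylation of its methoxycarbenium ion with 2 (TMSOTf, CH2Cl2, −78 °C) gives the methyl ether F3. Under the BBr3 conditions of step 10, F3 ionises at the benzylic methoxy group just as 17 does at its hydroxyl, and it returns to the route at 18 and hence 19.

Step 10. The C2 cation may lose the C3 proton to give a triarylethene, or undergo a 1,2-hydride shift, before ring closure. Prolonged exposure to BBr3 may also erode the C3 configuration through ring opening. The fallback decouples ring closure from deprotection and sets out from 17. BCl3 (1.2 equiv, CH2Cl2, −78 °C) closes the ring only, so 18 can be isolated and its trans configuration and ee checked. The six methyl ethers are then removed by hard-acid/soft-nucleophile cleavage with AlCl3/EtSH (CH2Cl2, 0 °C → rt), returning at 19.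

## Further compounds

F1 | step 7 | racemic 2-[1-(3,5-dimethoxyphenyl)-2,2-dimethoxyethyl]-1,3-dimethoxy-5-[2-(4-methoxyphenyl)ethyl]benzene | COC(OC)C(c1c(OC)cc(CCc2ccc(OC)cc2)cc1OC)c1cc(OC)cc(OC)c1
F2 | step 7 | 2-[(1R)-1-(3,5-dimethoxyphenyl)-2,2-dimethoxyethyl]-1,3-dimethoxy-5-[2-(4-methoxyphenyl)ethyl]benzene | COC(OC)[C@@H](c1c(OC)cc(CCc2ccc(OC)cc2)cc1OC)c1cc(OC)cc(OC)c1
F3 | step 9 | 2-[(1S)-2-(2,4-dimethoxyphenyl)-1-(3,5-dimethoxyphenyl)-2-methoxyethyl]-1,3-dimethoxy-5-[2-(4-methoxyphenyl)ethyl]benzene, both epimers at the methoxy-bearing carbon | COC(c1ccc(OC)cc1OC)[C@H](c1c(OC)cc(CCc2ccc(OC)cc2)cc1OC)c1cc(OC)cc(OC)c1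
F0 | step 10 | none | none
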